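At 2.5 d the flasks differ in their charge of substrate, with the time held, so I ask which way the fraction of the charge found as single ring moves with that charge.

| flask | substrate | remark | time |
|---|---|---|---|
| larch | 3.1 mM | run made earlier |  |
| delta | 30 mM |  | 2.5 d |
| gamma | 6.0 mM |  | 2.5 d |
| epsilon | 20 mM |  | 2.5 d |
| zeta | 10 mM |  | 2.5 d |

larch run (percent of the substrate charged)

| time / h | single ring / % | substrate / % |
|---|---|---|
| 4.00 | 55.9 | 23.3 |
| 10.0 | 64.3 | 11.1 |
| 20.0 | 63.3 | 11.2 |
| 30.0 | 60.1 | 9.9 |

(scatter of a reading: 0.5 percentage points)



- all flasks from highest to lowest amount of single ring, in percent of the substrate charged, at 2.5 d (delta / gamma / epsilon / zeta)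
- the same order at 6.0 h (delta / gamma / epsilon / zeta)
- the amount of single ring, in percent of the substrate charged of the flask you put first, at 2.5 d
- the amount of single ring, in percent of the substrate charged of the flask you put last, at 2.5 d

1. Turned round: for a single loss step, delta, the richest flask, leads if the lost fraction falls as the charge rises. That needs a loss of order below 1 in substrate; at order 1 the charge cancels and the flasks tie.

2. The larch run reads that order. Let S be the fraction of the charge present as single ring plus substrate. S falls at 0.0520 /h over the first interval and 0.00270 /h late, a ratio of 19.3. The mean substrate fraction drops by a factor of 5.87. The order reads 1.67, higher than the tie value, so dilution should win.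

3. I round the order to 2 and freeze the pair as a pre-equilibrium: over the larch readings from 10.0 h on, single ring reads 85.4% of S, and I hold that share. Then 1/S − 1 grows in proportion to the charge. That growth per mM of charge at a given time is the drain number G. Carrying the late larch slope forward gives, at 2.5 d, G = 0.188 /mM.

4. Single ring is then that share divided by 1 + G × charge: 40.1% in gamma and 12.9% in delta. At a shared time this falls as the charge rises, so I expect the same order at 6.0 h.

5. The forecast says gamma > zeta > epsilon > delta at 2.5 d, gamma > zeta > epsilon > delta at 6.0 h, with 44% and 17%: “Dilution wins at both times.” Its order matches mine, but its two amounts stand higher than mine.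

6. The flasks give gamma > zeta > epsilon > delta at 2.5 d and gamma > zeta > epsilon > delta at 6.0 h, with 42.3% and 13.7%.

    open dimer → ring dimer (k = 6.10 × 10⁻⁴ /min)
    2 substrate → open dimer (k = 0.500 /M/min)
    substrate + open dimer → open trimer (k = 0.350 /M/min)
    substrate ⇌ single ring (K = 5.70, k = 0.00570 /min)

Open trimer holds 47.3% of the charge in delta, more than the 16.7% in gamma. On a neighbour of delta charged with 12 mM, the carried G gives 26.2% single ring at 2.5 d, and that flask holds 28.1%.

(The readings are calculated with made-up constants, noise included.)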